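**Plan**
- Numbering used: ring C1 (C=O), C2=C3, C4 (OMe), C5 (CH2), C6 (quaternary, allyl). Side chain: C8 (CHMe), C7 (CHOAc‑aryl).
- Cuts: C2=C3 goes back to a trans‑3,4‑dimethoxycyclohexanone (loss of MeOH). Next, C5–C6 and C7–C8 are cut together (Prins–semipinacol) to an aryl acylal and a 1‑alkenylcyclopentanol silyl ether. Then C1–C6 is cut (alkenyl metal + ketone). Last, the cyclopentanone goes back to a D‑tartrate C4 unit and TosMIC.
- Enabling feature: the C1 ketone sits directly on the all‑carbon quaternary C6, which is the retron of a 1,2‑shift from C1 to C6, and C7–O is 1,4 to C1=O. The C2=C3–C4(OMe) unit is what remains of a C2‑symmetric vicinal dimethoxy pair. A C2‑symmetric five‑membered ring with a temporary C1–C5 bond can therefore serve as precursor, and either ring CH2 may migrate.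
- Forward order: the cyclopentanone ring is made first and the Z‑alkenyl arm is attached second. One step then joins the aryl carbon and expands the five‑ to the six‑membered ring. The enone is released last.
- Stereochemistry: C4 comes from D‑tartrate. C6 and C8 come from anti addition across the Z alkene. C7 comes from an open antiperiplanar transition state. The absolute sense of C6–C8 is relayed from the tartrate‑derived methoxy groups.

Key step: step 11

Assumption: compounds 1, 5, 9, 11 and 13 are taken as commercial.

Step 1
Reactants: 1 dimethyl D‑tartrate [dimethyl (2S,3S)-2,3-dihydroxybutanedioate]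
Product: 2 dimethyl (2S,3S)-2,3-dimethoxybutanedioate
Conditions: MeI (excess), Ag2O, MeCN, 40 °C, dark
Reagents that add atoms: iodomethane, CI
Why: Purdie methylation under neutral Ag2O conditions should etherify both carbinols without touching the two tartrate stereocentres, one of which becomes C4 of the target.

Step 2
Reactants: 2 dimethyl (2S,3S)-2,3-dimethoxybutanedioate
Product: 3 (2R,3R)-2,3-dimethoxybutane-1,4-diol
Conditions: LiAlH4, THF, 0 °C → reflux; H2O/NaOH work‑up
Reagents that add atoms: none
Why: Exhaustive LiAlH4 ester reduction should give the C2‑symmetric diol and leave the ether‑bearing stereocentres untouched (the descriptor changes only through the priority rules).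

Step 3
Reactants: 3 (2R,3R)-2,3-dimethoxybutane-1,4-diol
Product: 4 (2S,3S)-1,4-diiodo-2,3-dimethoxybutane
Conditions: PPh3, I2, imidazole, CH2Cl2, 0 °C → rt
Reagents that add atoms: iodine, II
Why: Appel‑type iodination replaces both primary hydroxyl groups by SN2 at CH2, so no stereocentre takes part.

Step 4
Reactants: 4 (2S,3S)-1,4-diiodo-2,3-dimethoxybutane; 5 p‑toluenesulfonylmethyl isocyanide (TosMIC)
Product: 7 (3R,4R)-1-isocyano-3,4-dimethoxy-1-tosylcyclopentane, via monoalkylated isocyanide 6 (not isolated)
Conditions: NaH (2.2 equiv), DMSO–Et2O, rt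
Reagents that add atoms: none
Why: Double alkylation of TosMIC as a carbonyl dianion equivalent (van Leusen ketone synthesis) should close the five‑membered ring by a favoured 5‑exo‑tet displacement, and C2 symmetry keeps the new ring carbon from being a stereocentre.

Step 5
Reactants: 7 (3R,4R)-1-isocyano-3,4-dimethoxy-1-tosylcyclopentane
Product: 8 (3R,4R)-3,4-dimethoxycyclopentan-1-one
Conditions: conc. aq HCl (cat.), Et2O–CH2Cl2, 0 °C, short contact
Reagents that add atoms: water, O
Why: Acid hydrolysis of the α‑tosyl isocyanide (second stage of the van Leusen ketone synthesis) should unmask the ketone fast enough at 0 °C that the β‑methoxy groups are not eliminated.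

Step 6
Reactants: 9 acetaldehyde
Product: 10 1,1-dibromoprop-1-ene
Conditions: CBr4, PPh3 (2 equiv), CH2Cl2, 0 °C
Reagents that add atoms: tetrabromomethane, BrC(Br)(Br)Br
Why: Ramirez dibromo‑olefination (first stage of the Corey–Fuchs sequence) converts the aldehyde with the ylide made in the flask from CBr4 and PPh3.

Step 7
Reactants: 10 1,1-dibromoprop-1-ene; 11 allyltributylstannane
Product: 12 (4Z)-4-bromohexa-1,4-diene
Conditions: Pd2(dba)3 (cat.), tri(2‑furyl)phosphine, toluene, 80 °C
Reagents that add atoms: none
Why: In this Stille coupling zerovalent palladium should insert selectively into the less hindered C–Br bond trans to the methyl group of the 1,1‑dibromoalkene, so the remaining bromine stays cis to methyl (Z).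

Step 8
Reactants: 13 3,4,5-trimethoxybenzaldehyde
Product: 14 (3,4,5-trimethoxyphenyl)methylene diacetate
Conditions: Ac2O, Bi(OTf)3 (cat.), MeCN, rt
Reagents that add atoms: acetic anhydride, CC(=O)OC(C)=O
Why: Lewis acid catalysed acylal formation adds acetic anhydride across the aldehyde C=O and stores the future C7 acetate in the electrophile.

Step 9
Reactants: 12 (4Z)-4-bromohexa-1,4-diene; 8 (3R,4R)-3,4-dimethoxycyclopentan-1-one
Product: 17 (3R,4R)-1-[(2Z)-hexa-2,5-dien-3-yl]-3,4-dimethoxycyclopentan-1-ol, via alkenyllithium 15 (not isolated), via alkenylcerium dichloride 16 (not isolated)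
Conditions: t‑BuLi (2 equiv), Et2O, −78 °C; anhydrous CeCl3, THF, −78 °C; then 8, −78 °C; H2O
Reagents that add atoms: none
Why: Bromine–lithium exchange keeps the alkene geometry and the weakly basic organocerium reagent should add 1,2 to the enolisable, elimination‑prone ketone, whose two faces are homotopic, so no new stereocentre arises.

Step 10
Reactants: 17 (3R,4R)-1-[(2Z)-hexa-2,5-dien-3-yl]-3,4-dimethoxycyclopentan-1-ol
Product: 18 {[(3R,4R)-1-[(2Z)-hexa-2,5-dien-3-yl]-3,4-dimethoxycyclopentyl]oxy}trimethylsilane
Conditions: TMSOTf, 2,6‑lutidine, CH2Cl2, −78 → 0 °C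
Reagents that add atoms: trimethylsilyl triflate, C[Si](C)(C)OS(=O)(=O)C(F)(F)F
Why: Buffered silylation of the hindered tertiary alcohol with TMSOTf should give the silyl ether that later supplies the silyl group for catalyst turnover.

Step 11
Reactants: 18 {[(3R,4R)-1-[(2Z)-hexa-2,5-dien-3-yl]-3,4-dimethoxycyclopentyl]oxy}trimethylsilane; 14 (3,4,5-trimethoxyphenyl)methylene diacetate
Product: 21 (2R,4R,5R)-2-allyl-2-[(1R,2S)-1-acetoxy-1-(3,4,5-trimethoxyphenyl)propan-2-yl]-4,5-dimethoxycyclohexan-1-one, via acetoxycarbenium triflate 19 (not isolated), via O-silylated ketone triflate 20 (not isolated)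
Conditions: 14 (1.2 equiv), TMSOTf (0.2 equiv), 2,6‑di‑tert‑butyl‑4‑methylpyridine (0.3 equiv), CH2Cl2, −78 → −30 °C
Reagents that add atoms: none
Why: Proposed new method: TMSOTf ionises acylal 14 to the acetoxycarbenium ion 19, the trisubstituted alkene of 18 attacks it through C8, and as positive charge builds at C6 the antiperiplanar ring CH2 (C5) shifts from the carbinol carbon C1 to C6, giving the O‑silylated ketone 20, which passes its silyl group on and so regenerates the catalyst. The closest known reaction types are the acetal‑initiated Prins–pinacol cascade (known with a tethered oxocarbenium ion), the halonium‑ or carbocation‑induced semipinacol ring expansion of 1‑alkenylcycloalkanols and the Lewis acid allylation of acylals to homoallylic acetates; new here is the untethered carbon electrophile on an unstrained, non‑styrenyl cyclopentanol. The six‑membered ring is closed by a 1,2‑shift ring expansion (C5–C6 made, the temporary C1–C5 bond broken, C1 turned into the ketone) and not by an end‑to‑end cyclisation. C6 and C8 are set together by the stereospecific anti addition of C7 and C5 across the Z alkene, C7 by an antiperiplanar open transition state in which the aryl group avoids the C8 methyl group (syn, as with crotylsilanes), and the absolute sense by the ring methoxy group cis to the alkenyl arm, which in the rotamer enforced by A1,3 strain (C–OSi bond in the alkene plane, both ring CH2 groups astride the π system) shields one alkene face, so that the electrophile enters from the other face and the CH2 next to that methoxy carbon migrates. Which CH2 migrates is constitutionally irrelevant because the C2‑symmetric ring makes both shifts give the same skeleton, and the trisubstituted alkene should outcompete the monosubstituted allyl alkene as nucleophile. The shift must outrun proton loss, acetate capture and Friedel–Crafts closure of the electron‑rich arene onto C6, which the aligned C1–C5 bond and the push of the silyloxy oxygen should secure.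

Step 12
Reactants: 21 (2R,4R,5R)-2-allyl-2-[(1R,2S)-1-acetoxy-1-(3,4,5-trimethoxyphenyl)propan-2-yl]-4,5-dimethoxycyclohexan-1-one
Product: 22 megaphone acetate [(1R,2S)-2-[(1R,5R)-5-methoxy-2-oxo-1-(prop-2-en-1-yl)cyclohex-3-en-1-yl]-1-(3,4,5-trimethoxyphenyl)propyl acetate]
Conditions: DBU (1.2 equiv), 4 Å molecular sieves, CH2Cl2, 0 °C → rt
Reagents that add atoms: none
Why: In this E1cB β‑elimination only C2 carries enolisable hydrogens (C6 is quaternary), so only the C3 methoxy group should leave, while the C4 methoxy stereocentre and the acetate stay under the non‑nucleophilic base.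

**Compound list**
1 | dimethyl D‑tartrate, dimethyl (2S,3S)-2,3-dihydroxybutanedioate | COC(=O)[C@@H](O)[C@H](O)C(=O)OC | starting material
2 | dimethyl (2S,3S)-2,3-dimethoxybutanedioate | COC(=O)[C@@H](OC)[C@H](OC)C(=O)OC | intermediate
3 | (2R,3R)-2,3-dimethoxybutane-1,4-diol | OC[C@@H](OC)[C@H](OC)CO | intermediate
4 | (2S,3S)-1,4-diiodo-2,3-dimethoxybutane | IC[C@@H](OC)[C@H](OC)CI | intermediate
5 | p‑toluenesulfonylmethyl isocyanide (TosMIC) | Cc1ccc(cc1)S(=O)(=O)C[N+]#[C-] | starting material
6 | 5-iodo-1-isocyano-3,4-dimethoxypentyl p‑tolyl sulfone (tartrate centres unchanged, both C1 epimers) | Cc1ccc(cc1)S(=O)(=O)C([N+]#[C-])C[C@@H](OC)[C@H](OC)CI | intermediate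
7 | (3R,4R)-1-isocyano-3,4-dimethoxy-1-tosylcyclopentane | Cc1ccc(cc1)S(=O)(=O)C1([N+]#[C-])C[C@@H](OC)[C@H](OC)C1 | intermediate
8 | (3R,4R)-3,4-dimethoxycyclopentan-1-one | O=C1C[C@@H](OC)[C@H](OC)C1 | intermediate
9 | acetaldehyde | CC=O | starting material
10 | 1,1-dibromoprop-1-ene | CC=C(Br)Br | intermediate
11 | allyltributylstannane | C=CC[Sn](CCCC)(CCCC)CCCC | starting material
12 | (4Z)-4-bromohexa-1,4-diene | C=CC/C(Br)=C/C | intermediate
13 | 3,4,5-trimethoxybenzaldehyde | COc1cc(C=O)cc(OC)c1OC | starting material
14 | (3,4,5-trimethoxyphenyl)methylene diacetate | CC(=O)OC(OC(C)=O)c1cc(OC)c(OC)c(OC)c1 | intermediate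
15 | hexa-2,5-dien-3-yllithium (lithium cis to methyl) | C=CC/C([Li])=C/C | intermediate
16 | (hexa-2,5-dien-3-yl)cerium dichloride (cerium cis to methyl) | C=CC/C([Ce](Cl)Cl)=C/C | intermediate
17 | (3R,4R)-1-[(2Z)-hexa-2,5-dien-3-yl]-3,4-dimethoxycyclopentan-1-ol | C=CC/C(=C/C)C1(O)C[C@@H](OC)[C@H](OC)C1 | intermediate
18 | trimethylsilyl ether of 17 | C=CC/C(=C/C)C1(O[Si](C)(C)C)C[C@@H](OC)[C@H](OC)C1 | intermediate
19 | acetoxy(3,4,5-trimethoxyphenyl)methylium triflate | CC(=O)[O+]=Cc1cc(OC)c(OC)c(OC)c1.[O-]S(=O)(=O)C(F)(F)F | intermediate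
20 | O‑trimethylsilyl oxocarbenium triflate of 21 | C=CC[C@]1([C@H](C)[C@@H](OC(C)=O)c2cc(OC)c(OC)c(OC)c2)C[C@@H](OC)[C@H](OC)CC1=[O+][Si](C)(C)C.[O-]S(=O)(=O)C(F)(F)F | intermediate
21 | (2R,4R,5R)-2-allyl-2-[(1R,2S)-1-acetoxy-1-(3,4,5-trimethoxyphenyl)propan-2-yl]-4,5-dimethoxycyclohexan-1-one | C=CC[C@]1([C@H](C)[C@@H](OC(C)=O)c2cc(OC)c(OC)c(OC)c2)C[C@@H](OC)[C@H](OC)CC1=O | intermediate
22 | megaphone acetate | C=CC[C@]1([C@H](C)[C@@H](OC(C)=O)c2cc(OC)c(OC)c(OC)c2)C[C@@H](OC)C=CC1=O | target

**Step count and risks**
Total step count: 12. Longest linear sequence: 9 (steps 1–5 and 9–12).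

**Steps most likely to fail**

1. Step 11.
 - What may go wrong: the oxygen‑deactivated alkene may attack the acetoxycarbenium ion too slowly. Ionisation of the tertiary allylic silyl ether or Friedel–Crafts self‑condensation of the arene could then take over. Discrimination of the two alkene faces by the remote methoxy group may also be low.
 - Fallback (known reaction types only), from 17 back to 21: N‑bromosuccinimide in CH2Cl2/i‑PrOH at −20 °C triggers the known halonium‑induced semipinacol ring expansion, which makes the same C5–C6 bond, and gives the β‑bromo ketone F1.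
 - A nickel‑catalysed reductive acylation of the secondary bromide follows (NiCl2(dme), 4,4'‑di‑tert‑butyl‑2,2'‑bipyridine, Zn, DMA, 3,4,5‑trimethoxybenzoyl chloride). It gives the 1,4‑diketone F2, whose C8 centre lies next to the aryl ketone and can be corrected by base equilibration.
 - Felkin–Anh‑controlled reduction of the aryl ketone with LiBH(s‑Bu)3 at −78 °C gives the C7‑epimeric alcohol F3.
 - A Mitsunobu reaction with acetic acid (PPh3, diisopropyl azodicarboxylate) inverts C7 and installs the acetate in one operation, which returns the route to 21.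

2. Step 9.
 - What may go wrong: enolisation of the ketone followed by loss of methoxide, slow addition of the hindered Z‑alkenyl metal, proton abstraction from the bis‑allylic CH2, or erosion of alkene geometry on warming.
 - Fallback, from 8 back to 18: the slimmer and far less basic 1‑propynylmagnesium bromide (LaCl3·2LiCl, THF, 0 °C) is added to 8 to give the propargylic alcohol F4. TMSOTf/2,6‑lutidine then gives its silyl ether F5.
 - A copper hydride catalysed hydroallylation follows ((IPr)CuCl, LiOt‑Bu, (EtO)2MeSiH, allyl diethyl phosphate, THF). It adds hydrogen to the methyl‑bearing alkyne carbon and allyl to the carbon next to the oxygenated centre in syn fashion. This places the ring carbon cis to methyl and delivers 18, so the alkene is built after, not before, the C1–C6 bond.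

3. Step 7.
 - What may go wrong: a second coupling at the remaining C–Br bond, dehydrobromination of the product under palladium catalysis, migration of the allyl double bond into conjugation, or loss of the volatile product.
 - Fallback, from 9 back to 12: a Wittig reaction of 9 with ethyl bromo(triphenylphosphoranylidene)acetate gives ethyl (Z)-2-bromobut-2-enoate F6.
 - i‑Bu2AlH (CH2Cl2, −78 °C) gives (Z)-2-bromobut-2-en-1-ol F7, and PBr3 (Et2O, 0 °C) gives (Z)-1,2-dibromobut-2-ene F8.
 - Direct substitution of the allylic bromide with vinylmagnesium bromide under Li2CuCl4 catalysis (THF, −30 °C) gives 12. The Z geometry is fixed by the stabilised ylide instead of by site‑selective oxidative addition.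

**Further compounds**
F1 | step 11 | (2S,4R,5R)-2-allyl-2-[(1S)-1-bromoethyl]-4,5-dimethoxycyclohexan-1-one | C=CC[C@]1([C@H](C)Br)C[C@@H](OC)[C@H](OC)CC1=O
F2 | step 11 | (2R,4R,5R)-2-allyl-4,5-dimethoxy-2-[(2S)-1-oxo-1-(3,4,5-trimethoxyphenyl)propan-2-yl]cyclohexan-1-one | C=CC[C@]1([C@H](C)C(=O)c2cc(OC)c(OC)c(OC)c2)C[C@@H](OC)[C@H](OC)CC1=O
F3 | step 11 | (2R,4R,5R)-2-allyl-2-[(1S,2S)-1-hydroxy-1-(3,4,5-trimethoxyphenyl)propan-2-yl]-4,5-dimethoxycyclohexan-1-one | C=CC[C@]1([C@H](C)[C@H](O)c2cc(OC)c(OC)c(OC)c2)C[C@@H](OC)[C@H](OC)CC1=O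
F4 | step 9 | (3R,4R)-3,4-dimethoxy-1-(prop-1-yn-1-yl)cyclopentan-1-ol | CC#CC1(O)C[C@@H](OC)[C@H](OC)C1
F5 | step 9 | trimethylsilyl ether of F4 | CC#CC1(O[Si](C)(C)C)C[C@@H](OC)[C@H](OC)C1
F6 | step 7 | ethyl (Z)-2-bromobut-2-enoate | CCOC(=O)/C(Br)=C/C
F7 | step 7 | (Z)-2-bromobut-2-en-1-ol | OC/C(Br)=C/C
F8 | step 7 | (Z)-1,2-dibromobut-2-ene | BrC/C(Br)=C/C
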